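(The earlier runs and the new flask stem from a simulated flask from invented constants, and the scatter is random.)

I decide to count in the logarithms of what is left of each substrate and to build the flask up one process at a time.

the same everywhere: left-handed substrate 0.20 M; right-handed substrate 0.20 M
- south: coupling partner 2 equiv; free catalyst 0.17 mol%; run made earlier
- south-west: coupling partner 2 equiv; free catalyst 0.67 mol%; run made earlier
- theta: coupling partner 2.00 equiv; free catalyst 0.5 mol%; time 6.0 h
- alpha: coupling partner 2.00 equiv; free catalyst 0.12 mol%; time 6.0 h

| run | time / h | right-handed substrate / % | left-handed substrate / % | left-handed product / % |
|---|---|---|---|---|
| south | 0.833 | 35 | 21 | 27 |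
| south | 1.50 | 29 | 20 | 35 |
| south | 2.50 | 21 | 16 | 35 |
| south | 3.00 | 29 | 13 | 35 |
| south-west | 0.833 | 23 | 14 | 38 |
| south-west | 1.50 | 24 | 13 | 39 |
| south-west | 2.50 | 18 | 1 | 44 |
| south-west | 3.00 | 17 | 8 | 41 |

(each reading ± 2 percentage points)

- free catalyst is single-handed; left-handed substrate and right-handed substrate are mirror images of each other, charged as a racemate, each of them at the stated concentration
- an excess is the difference of the two amounts in percent of their sum
- an excess is below zero if the other one leads

1. the winner by excess of right-handed substrate over left-handed substrate among what is left of the two; "neither" if no more than 2 percentage points parts them (theta / alpha / neither)
2. excess of right-handed substrate over left-handed substrate among what is left of the two at the end, theta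
3. excess of right-handed substrate over left-handed substrate among what is left of the two at the end, alpha

First I take the main step by itself: the left-handed substrate is coupled, and I suppose that the logarithm of its share left grows in proportion to catalyst loading × time. Scaling the first south-west reading to theta gives

ln(charge / c left-handed substrate) = 6.84

This reckoning puts the left-handed substrate at 0.107% of its charge, and with the right-handed substrate taken as untouched it puts the excess in theta at 99.8%.

Next I add the right-handed substrate, which I suppose is coupled more slowly by the same catalyst and partner, so that the two logarithms keep a fixed proportion. In the south run the right-handed substrate reads 21% and then 29%. I take this substrate as only consumed, so I put the climb down to scatter and pool these two readings, and likewise the left-handed ones beside them: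

s = 1.79

I carry this reading: the selectivity factor s, the logarithm of the left-handed share left over that of the right-handed share left. With it, my reckoned excess for theta falls to 90.7%.

Then I add the slowing that the readings show. Between two scattered readings of the south-west run the left-handed logarithm grows 1.44-fold while time grows 3.60-fold, so I read a power of 0.284 and apply it to loading × time. Scaling from the last south-west reading gives left-handed logarithms of 2.05 for theta and 1.37 for alpha. Dividing each by s, I reckon these excesses:

theta 42.3%, alpha 29.2%

The forecast names theta, with 42% (32% to 54%) for theta and 26% (20% to 33%) for alpha, holding that “catalyst loading and time seem interchangeable”. My figure for alpha stands higher than the forecast's.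

The flasks give theta as the winner, with 50.6% in theta and 36.8% in alpha.

    coupling partner + free catalyst + left-handed substrate → free catalyst + left-handed product (k = 220 /M²/min)
    2 free catalyst ⇌ resting dimer, settled at all times (K = 400 /M)
    coupling partner + free catalyst + right-handed substrate → free catalyst + right-handed product (k = 110 /M²/min)
    2 free catalyst → spent catalyst (k = 28.0 /M/min)

Theta ends with 11% of its charged left-handed substrate, and s turns that into 28.7% of the charged right-handed substrate and an excess of 45.2%, while theta holds 33% of that charge. The neighbour of alpha with 0.500 equiv of coupling partner ends with 73% of its charged left-handed substrate. There s gives 83.9% of the charged right-handed substrate and an excess of 6.93%. That neighbour holds 85% of its charged right-handed substrate, with an excess of 7.88%.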